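Calamenene numbering (C1 CH3, C4 isopropyl, C6 CH3, C8 OH; unit B primed). Ring A is opened by removing C5(H)–C6(CH3) as a propyne unit. This leaves C7=C8(OSi)–C8a=C4a as a 2-siloxydiene whose C7 terminus already carries unit B through C5'. One thermal [4+2] addition of phenyl 1-propynyl sulfone, then base-induced loss of benzenesulfinate, forms C6–C7 and C4a–C5, aromatises ring A and creates the crowded C7–C5' biaryl without aryl–aryl coupling. The feature exploited is the para relation of C5 to the C8 oxygen. The precursor is the (Z)-silyl dienol ether of an arylacetyl p-menthene from (S)-carvone; unit B comes from the same cycloaddition.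

Key step: step 12

Assumption: the SMILES defines C1, C4, C1' and C4' (1S,4R, trans, in both units) but not the sense of the tetra-ortho-substituted C7–C5' axis; this axis arises in the key step and should be configurationally stable, so either atropisomer fits the given structure, and if both form they would be separated by chromatography as the bis-silyl ether or as the free bisphenol.

Assumption: phenyl 1-propynyl sulfone is taken as a catalogue reagent.

Design note: calamenene means 1,6-dimethyl-4-(propan-2-yl)-1,2,3,4-tetrahydronaphthalene. Both phenol oxygens travel as TBS ethers, and unit B keeps the group delivered by its own cycloaddition. No protecting-group exchange is then needed, and one fluoride treatment ends the synthesis. The arylacetyl ketone is built by a two-component Weinreb acylation from an amide that also supplies the methyl ketone. Comments on unit B intermediates use primed locants; their names use plain calamenene locants.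

**Route**

Step 1
Reactants: 1 (S)-(+)-carvone
Product: 3 (2S,5S)-2-methyl-5-(propan-2-yl)cyclohexanone (trans-carvomenthone), via carvomenthone C2-epimer mixture 2 (not isolated)
Conditions: H2 (3 bar), Pd/C, EtOAc, rt; filter; NaOMe (cat.), MeOH, rt; chromatographic removal of the residual cis epimer, which is re-equilibrated
Reagents that add atoms: none
Why: Heterogeneous catalytic hydrogenation should saturate both C=C bonds without touching the isopropyl-bearing centre (later C4 and C4'), and base-catalysed enolate epimerisation then drives the methyl-bearing carbon (later C1 and C1') to the diequatorial trans isomer, so this centre is set under thermodynamic control by the carvone stereocentre.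

Step 2
Reactants: 3 trans-carvomenthone
Product: 5 (3R,6S)-6-methyl-3-(propan-2-yl)cyclohex-1-en-1-yl trifluoromethanesulfonate, via lithium enolate 4 (not isolated)
Conditions: LDA (commercial solution), THF, −78 °C, slow addition of 3; PhNTf2, −78 °C to rt
Reagents that add atoms: N-phenylbis(trifluoromethanesulfonimide), O=S(=O)(N(c1ccccc1)S(=O)(=O)C(F)(F)F)C(F)(F)F
Why: Kinetic enolate formation with the hindered lithium amide takes a proton from the CH2 flank, so the methyl-bearing centre is never enolised, and O-triflation of the enolate with the triflimide is the standard enol triflate synthesis.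

Step 3
Reactants: 5 enol triflate
Product: 6 (3R,6S)-N-methoxy-N,6-dimethyl-3-(propan-2-yl)cyclohex-1-ene-1-carboxamide
Conditions: CO (1 atm), MeNHOMe·HCl, Pd(OAc)2 (cat.), Xantphos (cat.), Et3N, DMF, 60 °C
Reagents that add atoms: carbon monoxide, [C-]#[O+]; N,O-dimethylhydroxylamine hydrochloride, CNOC.Cl
Why: Palladium-catalysed aminocarbonylation of an enol triflate (oxidative addition, CO insertion, capture of the acylpalladium by the hydroxylamine) is established for cyclohexenyl triflates and installs the future C8 and C8' without touching either stereocentre.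

Step 4
Reactants: 6 Weinreb amide
Product: 7 1-[(3R,6S)-6-methyl-3-(propan-2-yl)cyclohex-1-en-1-yl]ethanone
Conditions: MeMgBr, THF, 0 °C; aqueous work-up
Reagents that add atoms: methylmagnesium bromide, C[Mg]Br
Why: Weinreb ketone synthesis, in which the N-methoxy-N-methylamide accepts a single Grignard addition at the carbonyl carbon and releases the enone only on work-up, so neither over-addition nor conjugate addition is expected.

Step 5
Reactants: 7 methyl ketone
Product: 8 tert-butyl(dimethyl)({1-[(3R,6S)-6-methyl-3-(propan-2-yl)cyclohex-1-en-1-yl]ethenyl}oxy)silane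
Conditions: TBSOTf, Et3N, CH2Cl2, 0 °C; cold NaHCO3 wash, filtration through deactivated silica, amine stripped with toluene
Reagents that add atoms: tert-butyldimethylsilyl trifluoromethanesulfonate, CC(C)(C)[Si](C)(C)OS(=O)(=O)C(F)(F)F
Why: Soft enolisation (silyl triflate activation of the carbonyl, amine deprotonation) removes a methyl proton faster than the hindered tertiary γ-hydrogen at C4', which is the usual outcome for 1-acetylcyclohexenes and gives the cross-conjugated 2-siloxydiene with both stereocentres intact.

Step 6
Reactants: 8 2-siloxydiene; 9 phenyl 1-propynyl sulfone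
Product: 12 (1S,4R)-8-(tert-butyldimethylsilyloxy)calamenene, via vinyl sulfone cycloadduct 10 (not isolated), via allylic sulfone diene 11 (not isolated)
Conditions: 9 (1.5 equiv), BHT (cat.), toluene, 110 °C, sealed tube; cool; DBU, rt to 50 °C
Reagents that add atoms: none
Why: Diels–Alder reaction of a 2-siloxydiene with an acetylenic sulfone in the para orientation (CH2 terminus C7' to the methyl-bearing alkyne carbon C6', C4a' to the sulfonyl carbon C5'), followed by base-mediated double-bond shift and elimination of benzenesulfinate, should give the aromatic ring of unit B as its silyl ether and rehearses step 12 on an unhindered diene.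

Step 7
Reactants: 12 8-(TBSO)calamenene
Product: 13 (1S,4R)-5-bromo-8-(tert-butyldimethylsilyloxy)calamenene
Conditions: NBS (1.0 equiv), MeCN, 0 °C to rt, dark
Reagents that add atoms: N-bromosuccinimide, O=C1CCC(=O)N1Br
Why: Electrophilic aromatic bromination with NBS in a polar solvent goes para to the oxygen donor, and the bulky silyl ether together with the C6' methyl group shields the only other free position C7', so bromine should enter at C5'.

Step 8
Reactants: 13 aryl bromide
Product: 16 [(1S,4R)-8-(tert-butyldimethylsilyloxy)calamenen-5-yl]methanol, via aryllithium 14 (not isolated), via aryl aldehyde 15 (not isolated)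
Conditions: n-BuLi, THF, −78 °C; DMF, −78 to 0 °C; AcOH (1 equiv), MeOH, then NaBH4, 0 °C
Reagents that add atoms: N,N-dimethylformamide, CN(C)C=O
Why: Bromine–lithium exchange, formylation of the aryllithium with DMF and borohydride reduction of the aldehyde in the same flask are standard on 2,6-disubstituted aryl bromides, the acetic acid neutralises the lithium alkoxide so that the base-sensitive para-silyloxy aldehyde is not desilylated, and the new carbon becomes C7.

Step 9
Reactants: 16 benzylic alcohol
Product: 18 (1S,4R)-5-(chloromethyl)-8-(tert-butyldimethylsilyloxy)calamenene, via benzylic mesylate 17 (not isolated)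
Conditions: MsCl, Et3N, CH2Cl2, 0 °C to rt; short plug, used at once
Reagents that add atoms: methanesulfonyl chloride, CS(=O)(=O)Cl
Why: Mesylation of an electron-rich benzylic alcohol is followed at once by nucleophilic displacement with the chloride released, and these mildly basic conditions spare the aryl silyl ether.

Step 10
Reactants: 18 benzylic chloride; 6 Weinreb amide
Product: 20 2-[(1S,4R)-8-(tert-butyldimethylsilyloxy)calamenen-5-yl]-1-[(3R,6S)-6-methyl-3-(propan-2-yl)cyclohex-1-en-1-yl]ethanone, via benzylic Grignard reagent 19 (not isolated)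
Conditions: Mg turnings (excess, I2-activated), 2-MeTHF, 0 °C, slow addition of dilute 18; then 6 (1.3 equiv), 0 °C to rt; aqueous work-up
Reagents that add atoms: none
Why: Magnesium insertion into a benzylic chloride under slow addition gives the Grignard reagent, whose blocked ortho positions leave only the CH2 carbon nucleophilic, and Weinreb ketone synthesis with 6 forms the C7–C8 bond and stops at the ketone.

Step 11
Reactants: 20 arylacetyl menthene
Product: 21 (Z)-tert-butyldimethylsilyl dienol ether of 20 (C7=C8 double bond, aryl cis to OTBS, C8a=C4a retained)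
Conditions: TBSOTf, Et3N, CH2Cl2, 0 °C to rt; cold NaHCO3 wash, deactivated silica, amine stripped with toluene
Reagents that add atoms: tert-butyldimethylsilyl trifluoromethanesulfonate, CC(C)(C)[Si](C)(C)OS(=O)(=O)C(F)(F)F
Why: Soft enolisation takes the benzylic α-proton, far more acidic than the γ-hydrogen at C4, and allylic strain between the di-ortho-substituted aryl group and the menthenyl residue places the aryl group cis to oxygen, so the (Z)-dienol ether with the aryl group on the outside of the s-cis diene should result.

Step 12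
Reactants: 21 (Z)-silyl dienol ether; 9 phenyl 1-propynyl sulfone
Product: 24 (1S,4R,1'S,4'R)-8,8'-bis(tert-butyldimethylsilyloxy)-7,5'-bicalamenene, via vinyl sulfone cycloadduct 22 (not isolated), via allylic sulfone diene 23 (not isolated)
Conditions: 9 (3 equiv), BHT (cat.), o-xylene (concentrated), 140 °C, sealed tube, base-free; cool to rt; DBU (4 equiv), rt to 60 °C
Reagents that add atoms: none
Why: In its s-cis form the diene C7=C8(OTBS)–C8a=C4a combines with the acetylenic sulfone through an asynchronous pericyclic transition state in which the bond from nucleophilic C7 to the methyl-substituted alkyne carbon (C6) runs ahead of that from C4a to the carbon carrying sulfur (C5), and 1,4-cyclohexadiene 22 results. DBU then removes the doubly allylic, benzylic C7–H, reprotonation at C5 gives allylic sulfone 23, and 1,2-elimination of C4a–H and benzenesulfinate delivers the arene without an oxidant and with hydrogen at C5. The nearest precedent class is the cycloaddition of acetylenic sulfones, used as alkyne surrogates, to 2-silyloxy-1-vinylcyclohexene-type dienes, with the sulfonyl group later leaving as sulfinate, and step 6 runs it on the unhindered diene. Ring A closes by intermolecular [4+2] annulation onto the existing cyclohexene, two bonds in one operation. No new stereocentre survives, since C7 and C4a end as sp2 carbons while C1, C4, C1' and C4' are spectators, but the C7–C5' axis is fixed here, its sense following from approach anti to the C4 isopropyl group and from the aryl rotamer and not being steered by design. The selectivity needed is regiochemical (C7 to C6, not to C5) and rests on the match of the donor terminus with the acceptor β-carbon (para rule), while the Z geometry keeps the aryl group outside the diene and the absence of base in the first stage keeps 9 from isomerising to its allenyl form.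

Step 13
Reactants: 24 bis-silyl ether
Product: 25 (1S,4R,1'S,4'R)-8,8'-dihydroxy-7,5'-bicalamenene (CNP0145304.1)
Conditions: TBAF (excess), THF, rt to 50 °C, argon; AcOH quench
Reagents that add atoms: none
Why: Fluoride-induced desilylation of aryl silyl ethers is driven by the Si–F bond and the phenoxide leaving group, frees both phenols in one operation and touches neither the benzylic stereocentres nor the axis.

**Compound list**

1 | (S)-(+)-carvone | CC1=CC[C@@H](CC1=O)C(C)=C | starting material
2 | (5S)-2-methyl-5-(propan-2-yl)cyclohexanone, C2 epimers | O=C1C[C@@H](C(C)C)CCC1C | intermediate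
3 | (2S,5S)-2-methyl-5-(propan-2-yl)cyclohexanone (trans-carvomenthone) | O=C1C[C@@H](C(C)C)CC[C@@H]1C | intermediate
4 | lithium (3R,6S)-6-methyl-3-(propan-2-yl)cyclohex-1-en-1-olate | [Li]OC1=C[C@@H](C(C)C)CC[C@@H]1C | intermediate
5 | (3R,6S)-6-methyl-3-(propan-2-yl)cyclohex-1-en-1-yl trifluoromethanesulfonate | O=S(=O)(OC1=C[C@@H](C(C)C)CC[C@@H]1C)C(F)(F)F | intermediate
6 | (3R,6S)-N-methoxy-N,6-dimethyl-3-(propan-2-yl)cyclohex-1-ene-1-carboxamide | CON(C)C(=O)C1=C[C@@H](C(C)C)CC[C@@H]1C | intermediate
7 | 1-[(3R,6S)-6-methyl-3-(propan-2-yl)cyclohex-1-en-1-yl]ethanone | CC(=O)C1=C[C@@H](C(C)C)CC[C@@H]1C | intermediate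
8 | TBS dienol ether of 7 (2-siloxydiene) | C=C(O[Si](C)(C)C(C)(C)C)C1=C[C@@H](C(C)C)CC[C@@H]1C | intermediate
9 | phenyl 1-propynyl sulfone | CC#CS(=O)(=O)c1ccccc1 | starting material
10 | (1S,4R)-8-(TBSO)-5-(phenylsulfonyl)-4a,7-dihydrocalamenene (C5=C6 and C8=C8a; C4a undefined) | CC1=C(S(=O)(=O)c2ccccc2)C2C(=C(O[Si](C)(C)C(C)(C)C)C1)[C@@H](C)CC[C@@H]2C(C)C | intermediate
11 | (1S,4R)-8-(TBSO)-5-(phenylsulfonyl)-4a,5-dihydrocalamenene (C6=C7 and C8=C8a; C4a, C5 undefined) | CC1=CC(O[Si](C)(C)C(C)(C)C)=C2[C@@H](C)CC[C@H](C(C)C)C2C1S(=O)(=O)c1ccccc1 | intermediate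
12 | (1S,4R)-8-(tert-butyldimethylsilyloxy)calamenene | c1c(C)cc(O[Si](C)(C)C(C)(C)C)c2c1[C@@H](C(C)C)CC[C@@H]2C | intermediate
13 | (1S,4R)-5-bromo-8-(tert-butyldimethylsilyloxy)calamenene | Brc1c(C)cc(O[Si](C)(C)C(C)(C)C)c2c1[C@@H](C(C)C)CC[C@@H]2C | intermediate
14 | [(1S,4R)-8-(TBSO)calamenen-5-yl]lithium | [Li]c1c(C)cc(O[Si](C)(C)C(C)(C)C)c2c1[C@@H](C(C)C)CC[C@@H]2C | intermediate
15 | (1S,4R)-8-(TBSO)calamenene-5-carbaldehyde | O=Cc1c(C)cc(O[Si](C)(C)C(C)(C)C)c2c1[C@@H](C(C)C)CC[C@@H]2C | intermediate
16 | [(1S,4R)-8-(TBSO)calamenen-5-yl]methanol | OCc1c(C)cc(O[Si](C)(C)C(C)(C)C)c2c1[C@@H](C(C)C)CC[C@@H]2C | intermediate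
17 | [(1S,4R)-8-(TBSO)calamenen-5-yl]methyl methanesulfonate | CS(=O)(=O)OCc1c(C)cc(O[Si](C)(C)C(C)(C)C)c2c1[C@@H](C(C)C)CC[C@@H]2C | intermediate
18 | (1S,4R)-5-(chloromethyl)-8-(TBSO)calamenene | ClCc1c(C)cc(O[Si](C)(C)C(C)(C)C)c2c1[C@@H](C(C)C)CC[C@@H]2C | intermediate
19 | {[(1S,4R)-8-(TBSO)calamenen-5-yl]methyl}magnesium chloride | Cl[Mg]Cc1c(C)cc(O[Si](C)(C)C(C)(C)C)c2c1[C@@H](C(C)C)CC[C@@H]2C | intermediate
20 | 2-[(1S,4R)-8-(TBSO)calamenen-5-yl]-1-[(3R,6S)-6-methyl-3-(propan-2-yl)cyclohex-1-en-1-yl]ethanone | O=C(Cc1c(C)cc(O[Si](C)(C)C(C)(C)C)c2c1[C@@H](C(C)C)CC[C@@H]2C)C1=C[C@@H](C(C)C)CC[C@@H]1C | intermediate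
21 | (Z)-TBS dienol ether of 20 | CC(C)(C)[Si](C)(C)O/C(=C\c1c(C)cc(O[Si](C)(C)C(C)(C)C)c2c1[C@@H](C(C)C)CC[C@@H]2C)C1=C[C@@H](C(C)C)CC[C@@H]1C | intermediate
22 | 4a,7-dihydro cycloadduct of 21 and 9 (5-phenylsulfonyl; C5=C6 and C8=C8a; C4a, C7 undefined) | CC1=C(S(=O)(=O)c2ccccc2)C2C(=C(O[Si](C)(C)C(C)(C)C)C1c1c(C)cc(O[Si](C)(C)C(C)(C)C)c3c1[C@@H](C(C)C)CC[C@@H]3C)[C@@H](C)CC[C@@H]2C(C)C | intermediate
23 | 4a,5-dihydro isomer of 22 (allylic sulfone; C6=C7 and C8=C8a; C4a, C5 undefined) | CC1=C(c2c(C)cc(O[Si](C)(C)C(C)(C)C)c3c2[C@@H](C(C)C)CC[C@@H]3C)C(O[Si](C)(C)C(C)(C)C)=C2[C@@H](C)CC[C@H](C(C)C)C2C1S(=O)(=O)c1ccccc1 | intermediate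
24 | (1S,4R,1'S,4'R)-8,8'-bis(tert-butyldimethylsilyloxy)-7,5'-bicalamenene | Cc1cc2c(c(O[Si](C)(C)C(C)(C)C)c1-c1c(C)cc(O[Si](C)(C)C(C)(C)C)c3c1[C@@H](C(C)C)CC[C@@H]3C)[C@@H](C)CC[C@@H]2C(C)C | intermediate
25 | (1S,4R,1'S,4'R)-8,8'-dihydroxy-7,5'-bicalamenene (CNP0145304.1) | Cc1cc2c(c(O)c1-c1c(C)cc(O)c3c1[C@@H](C(C)C)CC[C@@H]3C)[C@@H](C)CC[C@@H]2C(C)C | target

**Step count**

Total step count: 13.
Longest linear sequence: 13 steps from (S)-carvone. Amide 6 is used twice, in steps 4 and 10, so all steps lie on one line.

**Steps most likely to fail**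

1. Step 12.
- Risk: the di-ortho-substituted aryl group stands perpendicular to the diene and screens both faces of C7. Bond formation between C7 and the methyl-bearing alkyne carbon may then be slower than thermal desilylation of the diene or polymerisation of the sulfone.
- Fallback, from 12 and 13 back to 24: the biaryl bond would be made between two finished arenes by Negishi coupling instead of by ring construction. TBAF in THF would free 12 to (1S,4R)-8-hydroxycalamenene F1. NBS with catalytic i-Pr2NH in CH2Cl2, the amine-mediated ortho-bromination of phenols, would give (1S,4R)-7-bromo-8-hydroxycalamenene F2. TBSOTf and 2,6-lutidine would then give (1S,4R)-7-bromo-8-(tert-butyldimethylsilyloxy)calamenene F3. Bromide 13 would be lithiated to 14 as in step 8 and transmetalated with ZnCl2 to the arylzinc chloride F4. F3 and F4 would be joined with Pd2(dba)3 and RuPhos in THF at 70 °C, a catalyst system established for tetra-ortho-substituted biaryls, to give 24.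

2. Step 7.
- Risk: the pseudoaxial C4' isopropyl group screens C5', so attack at C7' or radical bromination of a benzylic position may compete with the desired para substitution.
- Fallback, from 8 back to 16: the carbon on C5' would be brought in by the dienophile, so no aromatic substitution is needed. Diene 8 and methyl but-2-ynoate (toluene, 130 °C, sealed tube) should give, in the same para orientation, the cyclohexadiene ester F5. DDQ in toluene would dehydrogenate it to methyl (1S,4R)-8-(tert-butyldimethylsilyloxy)calamenene-5-carboxylate F6. i-Bu2AlH in CH2Cl2 would reduce F6 to 16.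

3. Step 10.
- Risk: Wurtz-type homocoupling during magnesium insertion, or sluggish addition of the hindered benzylic nucleophile, may consume the advanced chloride.
- Fallback, from 15 and 5 back to 20: no benzylic organometallic is used, and the C8–C8a bond is formed instead of C7–C8. Aldehyde 15 would be isolated by leaving out the borohydride in step 8. Wittig methoxymethylenation (Ph3P(CH2OMe)Cl, NaHMDS, THF) would give the aryl enol ether F7 as an E/Z mixture. Dilute HCl in THF would hydrolyse it to the arylacetaldehyde F8. Nozaki–Hiyama–Kishi coupling with enol triflate 5 (CrCl2, cat. NiCl2, DMF) would give the allylic alcohol F9 as carbinol epimers. Dess–Martin periodinane would oxidise F9 to 20.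

**Further compounds**

F1 | step 12 | (1S,4R)-8-hydroxycalamenene | c1c(C)cc(O)c2c1[C@@H](C(C)C)CC[C@@H]2C
F2 | step 12 | (1S,4R)-7-bromo-8-hydroxycalamenene | c1c(C)c(Br)c(O)c2c1[C@@H](C(C)C)CC[C@@H]2C
F3 | step 12 | (1S,4R)-7-bromo-8-(tert-butyldimethylsilyloxy)calamenene | c1c(C)c(Br)c(O[Si](C)(C)C(C)(C)C)c2c1[C@@H](C(C)C)CC[C@@H]2C
F4 | step 12 | [(1S,4R)-8-(TBSO)calamenen-5-yl]zinc chloride | Cl[Zn]c1c(C)cc(O[Si](C)(C)C(C)(C)C)c2c1[C@@H](C(C)C)CC[C@@H]2C
F5 | step 7 | methyl (1S,4R)-8-(TBSO)-4a,7-dihydrocalamenene-5-carboxylate (C4a undefined) | CC1=C(C(=O)OC)C2C(=C(O[Si](C)(C)C(C)(C)C)C1)[C@@H](C)CC[C@@H]2C(C)C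
F6 | step 7 | methyl (1S,4R)-8-(tert-butyldimethylsilyloxy)calamenene-5-carboxylate | COC(=O)c1c(C)cc(O[Si](C)(C)C(C)(C)C)c2c1[C@@H](C(C)C)CC[C@@H]2C
F7 | step 10 | (1S,4R)-5-(2-methoxyethenyl)-8-(TBSO)calamenene (E/Z) | COC=Cc1c(C)cc(O[Si](C)(C)C(C)(C)C)c2c1[C@@H](C(C)C)CC[C@@H]2C
F8 | step 10 | [(1S,4R)-8-(TBSO)calamenen-5-yl]acetaldehyde | O=CCc1c(C)cc(O[Si](C)(C)C(C)(C)C)c2c1[C@@H](C(C)C)CC[C@@H]2C
F9 | step 10 | 2-[(1S,4R)-8-(TBSO)calamenen-5-yl]-1-[(3R,6S)-6-methyl-3-(propan-2-yl)cyclohex-1-en-1-yl]ethanol (carbinol epimers) | OC(Cc1c(C)cc(O[Si](C)(C)C(C)(C)C)c2c1[C@@H](C(C)C)CC[C@@H]2C)C1=C[C@@H](C(C)C)CC[C@@H]1C
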